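- I began from the leftover: I asked how much of the substrate and of the reagent would remain at the end.

substrate 0.30 M; reagent 0.150 M (fed, over 2.0 h); free catalyst 0.42 mM; time 15 d

    substrate + catalyst intermediate B → catalyst intermediate C (k1 = 0.060 /M/s)
    catalyst intermediate C ⇌ catalyst intermediate D (K2 = 1.3, k2 = 0.026 /s)
    catalyst intermediate D ⇌ free catalyst + target (K3 = 3.3 M, k3 = 1.9 /s)
    catalyst intermediate A → catalyst intermediate B (k4 = 1.8 /s)
    reagent + free catalyst → catalyst intermediate A (k5 = 0.18 /M/s)

* which holds at 15 d: what has brought the reaction to rest, or that it has not come to rest (the reagent has run out first / all of the substrate has reacted / it is still moving / no working catalyst is left / forward and back rates have come level)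
* the target standing at 15 d, as a percentage of the substrate charged

- the reaction counts as stopped when no species that holds the substrate changes by six tenths of a point or more over the second half of the time
- run time (flask): 15 d

- Going round the cycle, I saw that free catalyst takes up reagent and passes through catalyst intermediates A and B by one-way steps, and that B then takes up substrate, also one-way, so each reagent consumed carries one substrate into the cycle.
- I folded the charges into the reagent ratio, 0.500, c(reagent) charged per c(substrate) charged, which reads as the share of the substrate that the reagent can turn over.
- With 0.150 M against 0.30 M, I took reagent as the limiting reagent, to run out first, and the target to stand at 50.0%.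
- I then tested whether that number was enough, first on time: the turnovers needed, c(reagent)/c(free catalyst), times a pass through substrate capture at its lowest c(substrate) and the step from C to D, plus the last decay of reagent on free catalyst, came to 0.771 d, far shorter than 15 d.
- I then put the first answer back in: that much target pushes step 3 backward, giving c(D)/c(free catalyst) = 0.0455, and with step 2 the catalyst holds 0.0313 mM of reacted substrate, far less than 0.150 M, so the second round gave 49.99%.
- The forecast gave "the reagent has run out first" and 49.99%, reasoning that “each reagent molecule converts exactly one substrate”.
- The flask gave "the reagent has run out first", with the target at 50.0%.
- In the flask, the ratio 0.500 stood beside that target, and half of the turnover of substrate with catalyst intermediate B was done at 0.350 d, far earlier than 15 d, with >99.9% of it done at 3.00 d, while at the end substrate stood at 50.0% and reagent at 0%. For the neighbour flask with 0.75 M of substrate the same ratio is 0.200, and that flask ended with the target at 20.0%.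

The numbers of this flask were set for the occasion.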